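The second is the unit to start in, since the forks of this flask are compared as rates per second.

free monomer 10 mM; initiator 0.25 mM; time 5.0 min

    free monomer + initiator → living end + monomer in chains (k1 = 11 M⁻¹ s⁻¹)
    free monomer + living end → monomer in chains + living end, rate k2*[living end]*[free monomer] (k2 = 210 M⁻¹ s⁻¹)
    living end → dead end B (k3 = 0.010 s⁻¹)
    2 initiator → spent initiator A (k4 = 3400 M⁻¹ s⁻¹)
    monomer in chains + living end → free monomer + living end, rate k5*[living end] as long as [monomer in chains] is above zero (k5 = 1.2 s⁻¹)

* average number of monomer units in a chain (chains begun, living or dead) at 5.0 min
* part of the free monomer that has reacted at 5.0 min

- where a step has two of a species, its rate is k times that concentration squared, and two are used at each turn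
- the average divides the monomer in chains by the number of chains begun, living and dead together
- run time (flask): 5.0 min

What can an initiator molecule do at the start? It can meet free monomer, at 0.110 s⁻¹, or go by self-destruction, at 1.70 s⁻¹, so the second road is faster, and its chance of starting a chain is 6.08%. With c(free monomer) held, that chance rises as c(initiator) falls. How many chains begin? Summed over the fall, with c(free monomer) held at its charge, 0.0453 mM.

What does a living end do? It adds free monomer at 210 M⁻¹ s⁻¹ times c(free monomer) and gives back at 1.2 s⁻¹. These balance at a floor of 5.71 mM, the equilibrium monomer concentration, so what shrinks is the gap above that floor.

But living ends die at 0.010 s⁻¹; how far does the gap close? Over 5.0 min the shrinking comes to 0.904. I call this the closure number, the adding constant times c(living end) summed over time up to the reading, and the gap is multiplied by e to its negative. So 59.5% of the gap closes, c(free monomer) reaches 7.45 mM, conversion is 25.5%, and dp is 56.3.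

Is starting the living ends at once fair? The first half-life of initiator, 0.588 s, is short beside a living end's mean life of 100 s, so I accept it.

The forecast gives dp 57 and conversion 25%, closing “about 60% of the gap”. My own figures differ from these: dp 56.3 against 57, and conversion 25.5% against 25%.

The simulation gives dp 56.8 and conversion 25.6%.

In this flask the self-destruction of initiator had half its turnover up to 5.0 min behind it by 0.433 s, and initiator stood at 0.264% of its charge at 0.500 min. Living ends then added and gave back monomer, falling from 0.0344 mM at 0.500 min to 0.00236 mM at 5.00 min, and at 50.0 min, with 0 mM of them, free monomer stood at 7.35 mM, above the floor. Read from the conversion, this flask's closure number is 0.911. For the neighbour flask with 25 mM of free monomer, the same reckoning gives 0.0797 mM of chains begun, a closure number of 1.59, conversion 61.4% and dp 193; the simulation of that neighbour flask gives 61.4% and 193.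

The constants used here are assumed; no experiment stands behind them.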